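The cyclopentenone ring (C8–C12, prostanoid numbering) is opened at C11–C12, and the C10–Cl bond is removed in the same disconnection. The ring carries chlorine on alkene carbon C10 and joins alkene carbon C11 to the tertiary carbinol C12. That is the imprint of chloride and palladium adding anti across a C10≡C11 triple bond, followed by addition of the C11–Pd bond to a C12 ketone. One catalytic operation thus closes the five-membered ring, installs chlorine and sets the only stereocentre under ligand control. The precursor is an acyclic terminal alkyne whose propargylic C9 is a dioxolane, linked through C8 to a C12 ketone that already bears the (Z)-octenyl chain.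

Key step: step 7

Remarks on the chemistry:
- Prostanoid numbering is used throughout (C1 ester carbon, C8–C12 ring, C20 chain end).
- Counting the carbon chain of the acyclic keto alkyne gives a dec-4-en-2-one (ten carbons), and it is named so.
- The carbinol centres made in the two aldol steps are racemic or diastereomer mixtures and are erased later.
- The C12 descriptor changes from S to R once C8 becomes sp2; the configuration itself is not touched.
- Which antipode of the bisoxazoline delivers the (S)-carbinol cannot be predicted and is fixed by experiment.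

Step 1
Reactants: 1 (Z)-non-3-en-1-ol
Product: 2 (Z)-non-3-enal
Conditions: Dess–Martin periodinane, NaHCO3, CH2Cl2, 0 °C; crude solution used at once
Reagents that add atoms: none
Why: Dess–Martin oxidation of a primary homoallylic alcohol under buffered, base-free conditions should stop at the skipped enal without moving the Z double bond into conjugation.

Step 2
Reactants: 3 4-(trimethylsilyl)but-3-yn-2-one; 2 (Z)-non-3-enal
Product: 5 (Z)-5-hydroxy-1-(trimethylsilyl)tridec-7-en-1-yn-3-one (racemic), via lithium enolate 4 (not isolated)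
Conditions: LiN(iPr)2, THF, −78 °C; then 2, −78 °C; AcOH quench at −78 °C
Reagents that add atoms: none
Why: Kinetic deprotonation of the methyl ketone and lithium-enolate aldol addition at low temperature should outrun enolization of the aldehyde; the new carbinol centre is racemic and is erased in step 6.

Step 3
Reactants: 5 (Z)-5-hydroxy-1-(trimethylsilyl)tridec-7-en-1-yn-3-one
Product: 6 (Z)-5-[(tert-butyldimethylsilyl)oxy]-1-(trimethylsilyl)tridec-7-en-1-yn-3-one
Conditions: TBSOTf, 2,6-lutidine, CH2Cl2, −78 °C
Reagents that add atoms: tert-butyldimethylsilyl trifluoromethanesulfonate, CC(C)(C)[Si](C)(C)OS(=O)(=O)C(F)(F)F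
Why: Silylation of the secondary alcohol with a silyl triflate and a hindered base is fast at low temperature and blocks retro-aldol and dehydration of the aldol in the next step.

Step 4
Reactants: 6 (Z)-5-[(tert-butyldimethylsilyl)oxy]-1-(trimethylsilyl)tridec-7-en-1-yn-3-one
Product: 7 2-{(Z)-2-[(tert-butyldimethylsilyl)oxy]dec-4-en-1-yl}-2-[(trimethylsilyl)ethynyl]-1,3-dioxolane
Conditions: TMSOCH2CH2OTMS, TMSOTf (cat.), CH2Cl2, −78 to −20 °C; pyridine quench
Reagents that add atoms: 1,2-bis(trimethylsilyloxy)ethane, C[Si](C)(C)OCCO[Si](C)(C)C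
Why: Silyl-triflate-catalysed ketalization with the bis-silyl ether of the diol is aprotic and is driven by formation of hexamethyldisiloxane, so the unhindered ynone carbonyl should be ketalized without touching the silyl ether or the Z alkene.

Step 5
Reactants: 7 2-{(Z)-2-[(tert-butyldimethylsilyl)oxy]dec-4-en-1-yl}-2-[(trimethylsilyl)ethynyl]-1,3-dioxolane
Product: 8 (Z)-1-(2-ethynyl-1,3-dioxolan-2-yl)dec-4-en-2-ol (racemic)
Conditions: Bu4NF, THF, 0 °C to rt
Reagents that add atoms: none
Why: Fluoride cleaves the O–Si bond and the alkynyl C–Si bond in one operation (fluoride desilylation), and the dioxolane is inert to these conditions.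

Step 6
Reactants: 8 (Z)-1-(2-ethynyl-1,3-dioxolan-2-yl)dec-4-en-2-ol
Product: 9 (Z)-1-(2-ethynyl-1,3-dioxolan-2-yl)dec-4-en-2-one
Conditions: Dess–Martin periodinane, NaHCO3, CH2Cl2, 0 °C; neutral work-up, used directly
Reagents that add atoms: none
Why: Buffered Dess–Martin oxidation is the mild, non-basic way to a skipped enone, so neither conjugation of the C14=C15 bond nor base-induced opening of the neighbouring ketal should occur.

Step 7
Reactants: 9 (Z)-1-(2-ethynyl-1,3-dioxolan-2-yl)dec-4-en-2-one
Product: 10 (S)-6-chloro-8-[(Z)-oct-2-en-1-yl]-1,4-dioxaspiro[4.4]non-6-en-8-ol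
Conditions: Pd(MeCN)4(BF4)2 (10 mol %), 2,2'-isopropylidenebis(4-tert-butyl-2-oxazoline) (12 mol %, the enantiomer that delivers the (S)-carbinol), LiCl (2 equiv), AcOH (2 equiv), 1,4-dioxane, 25 °C
Reagents that add atoms: lithium chloride, [Li+].[Cl-]
Why: Proposed new method: the bisoxazoline-bound cationic divalent palladium activates the C10≡C11 alkyne of 9, external chloride attacks the internal carbon C10 on the face opposite the metal, and the C11 alkenylpalladium so formed sits cis to the C9–C8 tether and inserts the C12 carbonyl, after which acetic acid protonates the palladium alkoxide and frees the catalyst without any change of oxidation state. The closest known reaction types are acetoxy- and halopalladation-initiated cyclizations of alkynes that finish by addition of the alkenyl–palladium bond to a tethered carbonyl group, and nickel-catalysed enantioselective anti-carbometallative cyclizations of alkynyl ketones. The cyclopentene closes in a 5-exo-trig addition to the C=O group, with C10=C11 left inside the ring. The C12 stereocentre is set by the chiral ligand, which differentiates the two faces of the palladium-coordinated ketone in the insertion step. The step needs chloride at C10, palladium at C11 and anti geometry: chloropalladation is reversible and only the C11-palladated anti adduct can reach the ketone through a five-membered transition state (the regioisomer would have to form a four-membered ring and the syn adduct holds palladium trans to the tether), so the tether itself enforces both selectivities. The dioxolane at C9 breaks the ynone conjugation that would otherwise send chloride to C11, and the weakly acidic, base-free medium should spare the skipped enone and the ketal.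

Step 8
Reactants: 10 (S)-6-chloro-8-[(Z)-oct-2-en-1-yl]-1,4-dioxaspiro[4.4]non-6-en-8-ol
Product: 11 (S)-2-chloro-4-hydroxy-4-[(Z)-oct-2-en-1-yl]cyclopent-2-en-1-one
Conditions: 1 M aq. HCl, THF, 0 °C to rt
Reagents that add atoms: water, O
Why: Acid hydrolysis of the dioxolane unmasks the C9 ketone; the chlorine and the emerging carbonyl disfavour ionization of the tertiary allylic alcohol, so C12 should keep its configuration.

Step 9
Reactants: 12 methyl hex-5-enoate; 13 (E)-but-2-enal
Product: 14 methyl (E)-7-oxohept-5-enoate
Conditions: second-generation Hoveyda–Grubbs catalyst (3 mol %), excess 13, CH2Cl2, 40 °C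
Reagents that add atoms: none
Why: Olefin cross-metathesis of a terminal alkene with an enal partner should give the E-enal, driven by loss of propene.

Step 10
Reactants: 11 (S)-2-chloro-4-hydroxy-4-[(Z)-oct-2-en-1-yl]cyclopent-2-en-1-one; 14 methyl (E)-7-oxohept-5-enoate
Product: 16 methyl (5E,12S,14Z)-10-chloro-7,12-dihydroxy-9-oxoprosta-5,10,14-trienoate (mixture at C7 and C8), via dilithio alkoxide enolate 15 (not isolated)
Conditions: LiN(iPr)2 (2.2 equiv), THF, −78 °C; then 14, −78 °C; AcOH quench at −78 °C
Reagents that add atoms: none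
Why: The first equivalent of base gives the C12 lithium alkoxide, which cannot be expelled from the C8 enolate made by the second, and this cross-conjugated enolate adds 1,2 to the enal (aldol addition); the C7 and C8 centres are mixtures of no consequence because step 11 erases both.

Step 11
Reactants: 16 methyl (5E,12S,14Z)-10-chloro-7,12-dihydroxy-9-oxoprosta-5,10,14-trienoate
Product: 19 methyl (5E,7E,12R,14Z)-12-acetoxy-10-chloro-9-oxoprosta-5,7,10,14-tetraenoate, via 7-acetate 17 (not isolated), via 12-hydroxy dienone 18 (not isolated)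
Conditions: Ac2O (excess), Et3N, DMAP (1 equiv), CH2Cl2, 0 °C to rt
Reagents that add atoms: acetic anhydride, CC(=O)OC(C)=O
Why: Acetylation of the secondary C7 hydroxyl, E1cB loss of acetate to the cross-conjugated dienone and DMAP-catalysed acetylation of the tertiary C12 hydroxyl should follow one another in one flask; the elimination is expected to give both C7 geometries, so the 7E ester 19 is carried on and any target 20 formed alongside is separated and pooled with the product of step 12.

Step 12
Reactants: 19 methyl (5E,7E,12R,14Z)-12-acetoxy-10-chloro-9-oxoprosta-5,7,10,14-tetraenoate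
Product: 20 methyl (5E,7Z,12R,14Z)-12-acetoxy-10-chloro-9-oxoprosta-5,7,10,14-tetraenoate
Conditions: hν (λ > 300 nm, Pyrex), degassed dilute benzene, rt, to the photostationary state; HPLC separation, 19 and other geometric isomers recycled
Reagents that add atoms: none
Why: Direct excitation of the dienone chromophore allows rotation about C7=C8 (enone E/Z photoisomerization) and so interconverts 19 and 20, while the isolated C14=C15 alkene does not absorb and C12 is not involved; separation and recycling should funnel the material to the 7Z isomer.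

Compound list
1 | (Z)-non-3-en-1-ol | CCCCC/C=C\CCO | starting material
2 | (Z)-non-3-enal | CCCCC/C=C\CC=O | intermediate
3 | 4-(trimethylsilyl)but-3-yn-2-one | CC(=O)C#C[Si](C)(C)C | starting material
4 | lithium 4-(trimethylsilyl)but-1-en-3-yn-2-olate | C=C(O[Li])C#C[Si](C)(C)C | intermediate
5 | (Z)-5-hydroxy-1-(trimethylsilyl)tridec-7-en-1-yn-3-one, racemic | CCCCC/C=C\CC(O)CC(=O)C#C[Si](C)(C)C | intermediate
6 | (Z)-5-[(tert-butyldimethylsilyl)oxy]-1-(trimethylsilyl)tridec-7-en-1-yn-3-one, racemic | CCCCC/C=C\CC(CC(=O)C#C[Si](C)(C)C)O[Si](C)(C)C(C)(C)C | intermediate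
7 | 2-{(Z)-2-[(tert-butyldimethylsilyl)oxy]dec-4-en-1-yl}-2-[(trimethylsilyl)ethynyl]-1,3-dioxolane, racemic | CCCCC/C=C\CC(CC1(C#C[Si](C)(C)C)OCCO1)O[Si](C)(C)C(C)(C)C | intermediate
8 | (Z)-1-(2-ethynyl-1,3-dioxolan-2-yl)dec-4-en-2-ol, racemic | CCCCC/C=C\CC(O)CC1(C#C)OCCO1 | intermediate
9 | (Z)-1-(2-ethynyl-1,3-dioxolan-2-yl)dec-4-en-2-one | CCCCC/C=C\CC(=O)CC1(C#C)OCCO1 | intermediate
10 | (S)-6-chloro-8-[(Z)-oct-2-en-1-yl]-1,4-dioxaspiro[4.4]non-6-en-8-ol | CCCCC/C=C\C[C@@]1(O)C=C(Cl)C2(OCCO2)C1 | intermediate
11 | (S)-2-chloro-4-hydroxy-4-[(Z)-oct-2-en-1-yl]cyclopent-2-en-1-one | CCCCC/C=C\C[C@@]1(O)C=C(Cl)C(=O)C1 | intermediate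
12 | methyl hex-5-enoate | C=CCCCC(=O)OC | starting material
13 | (E)-but-2-enal | C/C=C/C=O | starting material
14 | methyl (E)-7-oxohept-5-enoate | O=C/C=C/CCCC(=O)OC | intermediate
15 | dilithium alkoxide enolate of 11 (C12–OLi, C8=C9–OLi) | CCCCC/C=C\C[C@@]1(O[Li])C=C(Cl)C(O[Li])=C1 | intermediate
16 | methyl (5E,12S,14Z)-10-chloro-7,12-dihydroxy-9-oxoprosta-5,10,14-trienoate, mixture at C7 and C8 | CCCCC/C=C\C[C@@]1(O)C=C(Cl)C(=O)C1C(O)/C=C/CCCC(=O)OC | intermediate
17 | methyl (5E,12S,14Z)-7-acetoxy-10-chloro-12-hydroxy-9-oxoprosta-5,10,14-trienoate, mixture at C7 and C8 | CCCCC/C=C\C[C@@]1(O)C=C(Cl)C(=O)C1C(OC(C)=O)/C=C/CCCC(=O)OC | intermediate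
18 | methyl (5E,7E,12R,14Z)-10-chloro-12-hydroxy-9-oxoprosta-5,7,10,14-tetraenoate | CCCCC/C=C\C[C@@]1(O)C=C(Cl)C(=O)/C1=C/C=C/CCCC(=O)OC | intermediate
19 | methyl (5E,7E,12R,14Z)-12-acetoxy-10-chloro-9-oxoprosta-5,7,10,14-tetraenoate | CCCCC/C=C\C[C@@]1(OC(C)=O)C=C(Cl)C(=O)/C1=C/C=C/CCCC(=O)OC | intermediate
20 | methyl (5E,7Z,12R,14Z)-12-acetoxy-10-chloro-9-oxoprosta-5,7,10,14-tetraenoate | CCCCC/C=C\C[C@@]1(OC(C)=O)C=C(Cl)C(=O)/C1=C\C=C\CCCC(=O)OC | target

Total step count: 12. Longest linear sequence: 11 steps (steps 1–8 and 10–12; step 9 prepares the side-chain aldehyde separately).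

Steps most likely to fail

1. Step 7. The alkenylpalladium may be protonated before it reaches the ketone (plain hydrochlorination of the alkyne), the ketone oxygen may attack the activated alkyne instead, or the ligand may discriminate the ketone faces poorly. The fallback uses known chemistry only; it sets out from 8 and returns at 11.
   - Iodination of the terminal alkyne (N-iodosuccinimide, cat. AgNO3, acetone) gives the iodoalkyne F1.
   - cis-Selective diimide reduction (2-nitrobenzenesulfonyl hydrazide, Et3N) gives the (Z)-iodoalkene F2.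
   - Buffered Dess–Martin oxidation gives the keto iodide F3.
   - Intramolecular Nozaki–Hiyama–Kishi addition (CrCl2, cat. NiCl2, DMF) closes C11–C12 to the racemic chlorine-free spiroketal carbinol F4.
   - Aqueous acid gives the racemic hydroxy enone F5.
   - Nucleophilic epoxidation (H2O2, NaOH, MeOH, 0 °C) gives the epoxy ketone F6.
   - HCl in THF opens the epoxide at the α-carbon and dehydrates to the racemic chloro enone F7.
   - Preparative chromatography on a chiral stationary phase separates the (S)-enantiomer, which is 11.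

2. Step 12. The photoisomerization may settle at a photostationary mixture poor in the 7Z isomer and may scramble C5=C6 in parallel. The fallback builds the 7Z geometry stereospecifically instead of adjusting it; it sets out from 11 and returns at 20.
   - TESOTf and 2,6-lutidine give the triethylsilyl ether F8.
   - Its lithium enolate (LiN(iPr)2, −78 °C) is transmetallated with Cp2ZrCl2 and added to 14. Zirconium enolates give erythro aldols whatever the enolate geometry, so this should give the 7,8-erythro aldol F9.
   - Dicyclohexylcarbodiimide with catalytic CuCl dehydrates by internal syn elimination. From an erythro aldol this places C6 cis to the C9 carbonyl and gives the 7Z silyl ether F10.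
   - HF·pyridine frees the 12-hydroxy 7Z dienone F11.
   - Ac2O and DMAP acetylate it to 20.

3. Step 10. The C12 lithium alkoxide may open the ring by retro-aldol cleavage, or the amide base may attack the chloro enone before C8 is deprotonated. The fallback avoids strong base; it sets out from 11 and returns at 16.
   - TMSOTf and Et3N silylate the tertiary alcohol and enolize the ketone in one operation to the bis-silyl dienol ether F12.
   - Mukaiyama aldol addition to 14 (BF3·OEt2, CH2Cl2, −78 °C) gives, after aqueous work-up, the 12-O-silyl aldol F13.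
   - Citric acid in methanol removes the tertiary trimethylsilyl ether and gives 16.

Further compounds
F1 | step 7 | (Z)-1-[2-(iodoethynyl)-1,3-dioxolan-2-yl]dec-4-en-2-ol, racemic | CCCCC/C=C\CC(O)CC1(C#CI)OCCO1
F2 | step 7 | (Z)-1-{2-[(Z)-2-iodoethenyl]-1,3-dioxolan-2-yl}dec-4-en-2-ol, racemic | CCCCC/C=C\CC(O)CC1(/C=C\I)OCCO1
F3 | step 7 | (Z)-1-{2-[(Z)-2-iodoethenyl]-1,3-dioxolan-2-yl}dec-4-en-2-one | CCCCC/C=C\CC(=O)CC1(/C=C\I)OCCO1
F4 | step 7 | 8-[(Z)-oct-2-en-1-yl]-1,4-dioxaspiro[4.4]non-6-en-8-ol, racemic | CCCCC/C=C\CC1(O)C=CC2(OCCO2)C1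
F5 | step 7 | 4-hydroxy-4-[(Z)-oct-2-en-1-yl]cyclopent-2-en-1-one, racemic | CCCCC/C=C\CC1(O)C=CC(=O)C1
F6 | step 7 | 4-hydroxy-4-[(Z)-oct-2-en-1-yl]-6-oxabicyclo[3.1.0]hexan-2-one, racemic, epoxide face not assigned | CCCCC/C=C\CC1(O)CC(=O)C2OC12
F7 | step 7 | 2-chloro-4-hydroxy-4-[(Z)-oct-2-en-1-yl]cyclopent-2-en-1-one, racemic | CCCCC/C=C\CC1(O)C=C(Cl)C(=O)C1
F8 | step 12 | (S)-2-chloro-4-[(Z)-oct-2-en-1-yl]-4-(triethylsilyloxy)cyclopent-2-en-1-one | CCCCC/C=C\C[C@@]1(O[Si](CC)(CC)CC)C=C(Cl)C(=O)C1
F9 | step 12 | methyl (5E,14Z)-10-chloro-7-hydroxy-9-oxo-12-(triethylsilyloxy)prosta-5,10,14-trienoate, 7,8-erythro, face at C8 not assigned | CCCCC/C=C\C[C@@]1(O[Si](CC)(CC)CC)C=C(Cl)C(=O)C1C(O)/C=C/CCCC(=O)OC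
F10 | step 12 | methyl (5E,7Z,14Z)-10-chloro-9-oxo-12-(triethylsilyloxy)prosta-5,7,10,14-tetraenoate | CCCCC/C=C\C[C@@]1(O[Si](CC)(CC)CC)C=C(Cl)C(=O)/C1=C\C=C\CCCC(=O)OC
F11 | step 12 | methyl (5E,7Z,12R,14Z)-10-chloro-12-hydroxy-9-oxoprosta-5,7,10,14-tetraenoate | CCCCC/C=C\C[C@@]1(O)C=C(Cl)C(=O)/C1=C\C=C\CCCC(=O)OC
F12 | step 10 | (S)-3-chloro-5-[(Z)-oct-2-en-1-yl]-2,5-bis(trimethylsilyloxy)cyclopenta-1,3-diene | CCCCC/C=C\C[C@@]1(O[Si](C)(C)C)C=C(Cl)C(O[Si](C)(C)C)=C1
F13 | step 10 | methyl (5E,14Z)-10-chloro-7-hydroxy-9-oxo-12-(trimethylsilyloxy)prosta-5,10,14-trienoate, mixture at C7 and C8 | CCCCC/C=C\C[C@@]1(O[Si](C)(C)C)C=C(Cl)C(=O)C1C(O)/C=C/CCCC(=O)OC
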